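**Plan**

- Retrosynthesis: the C2–C3 bond of the hexadecan-2-one chain is cut first (tetradecyl Grignard reagent plus an aldehyde). The aldehyde carbon is traced back to the CH2 terminus of a vinyl group on ring C2, and the butyl chain to a but-1-enyl group on ring C5.
- The two exocyclic C=C bonds (C1'=C2' of the vinyl group, C1''=C2'' of the butenyl group) are then cut together as a retro ring-opening cross-metathesis. This leaves meso 7-oxabicyclo[2.2.1]hept-2-ene and but-1-ene.
- Enabling feature: in the cis-oxolane O1/C2–C5, C2 and C5 each bear one carbon arm and C3/C4 are plain CH2. The ring is therefore the oxygen-bridge ring (O7, C1, C6, C5, C4) of the bicycle, and the two arms are the two halves of its C2=C3 alkene.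
- Forward: the oxolane is closed once, in step 1, by transannular bromoetherification of cyclohex-3-en-1-ol. Elimination gives the meso alkene, metathesis opens the carbocycle, and the chain is finished by hydroboration, hydrogenation, oxidation, Grignard addition and oxidation.
- Stereochemistry: the 2,5-cis relation is inherited from the bicycle. The absolute configuration comes from the chiral molybdenum alkylidene, which chooses between the two enantiotopic alkene carbons in step 3. No later step touches C2 or C5.

Key step: step 3

Remark: the aryloxide enantiomer that gives (2S,5R)-5 is chosen by trial, and the sense of induction would be checked on the first run (at the alcohol of step 4). The butenyl alkene is written as Z, the geometry this catalyst class favours; any E isomer converges in step 5.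

**Route**

Step 1
Reactants: 1 cyclohex-3-en-1-ol (racemic, commercial)
Product: 2 (±)-endo-2-bromo-7-oxabicyclo[2.2.1]heptane [rac-(1R,2R,4S), Br anti to the oxygen bridge]
Conditions: NBS (1.1 equiv), CH2Cl2, 0 → 23 °C, dark
Reagents that add atoms: N-bromosuccinimide, O=C1CCC(=O)N1Br
Why: Bromonium formation on the ring alkene and anti, transannular attack of the C1 hydroxyl on the distal alkene carbon (5-exo bromoetherification, the only alternative being an oxetane) close the 7-oxabicyclo[2.2.1]heptane, and the anti addition places bromine endo at a centre that step 2 removes again.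

Step 2
Reactants: 2 (±)-endo-2-bromo-7-oxabicyclo[2.2.1]heptane
Product: 3 7-oxabicyclo[2.2.1]hept-2-ene (meso)
Conditions: KOtBu (2 equiv), DMSO, 25 → 60 °C; product distilled out under reduced pressure, redistilled from CaH2
Reagents that add atoms: none
Why: E2 dehydrobromination with a strong hindered base in a dipolar aprotic solvent can only use the hydrogens on C3 (the bridgehead is excluded by Bredt's rule), so syn-periplanar loss of endo-H and endo-Br should give the symmetric strained alkene, as in the dehydrohalogenation of 2-halonorbornanes and 2-halo-7-azanorbornanes.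

Step 3
Reactants: 3 7-oxabicyclo[2.2.1]hept-2-ene; 4 but-1-ene
Product: 5 (2S,5R)-2-[(Z)-but-1-en-1-yl]-5-ethenyloxolane (cis)
Conditions: Mo(=N-1-Ad)(=CHCMe2Ph)(2,5-Me2C4H2N)(OAr*) 2 mol%, made in situ from Mo(=N-1-Ad)(=CHCMe2Ph)(2,5-Me2C4H2N)2 and Ar*OH; 4 (10 equiv), C6H6, 22 °C, 1 h, N2, sealed tube [Ad = adamantyl; Ar*OH = 3,3'-dibromo-2'-(tert-butyldimethylsilyloxy)-5,5',6,6',7,7',8,8'-octahydro-1,1'-binaphthalen-2-ol, using the enantiomer that gives 5]
Reagents that add atoms: none
Why: Asymmetric ring-opening cross-metathesis: the propylidene Mo=CHEt formed from the neophylidene and but-1-ene adds [2+2] to the exposed exo face of the strained C2=C3 bond of 3, the all-syn metallacyclobutane cycloreverts irreversibly with release of the bicyclic strain to give the Z-butenyl terminus and a ring-bound alkylidene, and that alkylidene takes CH2 from a second but-1-ene, which frees the vinyl terminus and returns Mo=CHEt. The closest known reactions are the Z- and enantioselective ring-opening cross-metatheses of meso oxabicyclic alkenes with aryl- and heteroatom-substituted terminal alkenes by this class of stereogenic-at-molybdenum monoaryloxide pyrrolide complexes, and with aliphatic 1-alkenes by chiral ruthenium carbenes. No ring is closed: the carbocycle is opened and the oxolane is simply the bridge ring O7/C1/C6/C5/C4 of 3, so the 2,5-cis relation is inherited. The two oxolane stereocentres receive their absolute configuration here, controlled by the stereogenic molybdenum centre and its aryloxide, which decide which of the two enantiotopic alkene carbons becomes bonded to the propylidene carbon. The step needs this enantiotopic-carbon selectivity and 1:1 capping instead of polymerisation or double capping; the ring strain of 3 makes it react far faster than but-1-ene self-couples, its mirror symmetry leaves the catalyst as the only differentiating element, and the α-branched, oxygen-bearing ring alkylidene is intercepted by the excess of small but-1-ene and resists transfer of CHEt to the second terminus.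

Step 4
Reactants: 5 (2S,5R)-2-[(Z)-but-1-en-1-yl]-5-ethenyloxolane
Product: 7 2-[(2R,5S)-5-[(Z)-but-1-en-1-yl]oxolan-2-yl]ethan-1-ol, via B-alkyl-9-BBN adduct 6 (not isolated)
Conditions: 9-BBN (1.1 equiv), THF, 0 → 23 °C; then 3 M aq NaOH, 30% H2O2, 0 → 23 °C
Reagents that add atoms: 9-borabicyclo[3.3.1]nonane (9-BBN), B1C2CCCC1CCC2 (boron fragment of 6); hydrogen peroxide, OO (hydroxyl oxygen of 7)
Why: Hydroboration with the bulky dialkylborane 9-BBN is far faster at a monosubstituted than at a Z-1,2-disubstituted alkene and places boron on the terminal carbon, and alkaline peroxide oxidation replaces boron by hydroxyl with retention, so only the vinyl group becomes the 2-hydroxyethyl arm and no stereocentre is formed or touched.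

Step 5
Reactants: 7 2-[(2R,5S)-5-[(Z)-but-1-en-1-yl]oxolan-2-yl]ethan-1-ol
Product: 8 2-[(2R,5R)-5-butyloxolan-2-yl]ethan-1-ol
Conditions: H2 (1 atm), 5% Pt/C, EtOAc, 23 °C
Reagents that add atoms: none
Why: Heterogeneous catalytic hydrogenation of the disubstituted alkene gives the butyl chain without creating a stereocentre, and platinum is chosen over palladium because it is less prone to move the double bond toward the ring oxygen or to cleave the allylic C–O bond, either of which would endanger C5.

Step 6
Reactants: 8 2-[(2R,5R)-5-butyloxolan-2-yl]ethan-1-ol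
Product: 9 2-[(2R,5R)-5-butyloxolan-2-yl]acetaldehyde
Conditions: Dess–Martin periodinane (1.2 equiv), NaHCO3, CH2Cl2, 0 → 23 °C; used directly
Reagents that add atoms: none
Why: Dess–Martin oxidation of a primary alcohol stops at the aldehyde under buffered, non-basic conditions, which protects the β-alkoxy aldehyde from β-elimination and thus C2 from epimerisation.

Step 7
Reactants: 9 2-[(2R,5R)-5-butyloxolan-2-yl]acetaldehyde; 10 tetradecylmagnesium chloride (commercial, 1.0 M in THF)
Product: 11 1-[(2R,5R)-5-butyloxolan-2-yl]hexadecan-2-ol (both epimers at the carbinol carbon)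
Conditions: 10 (1.3 equiv), THF, −78 → −20 °C; H2O/sat. aq NH4Cl quench
Reagents that add atoms: none
Why: Grignard addition of a primary alkylmagnesium halide to an unhindered aldehyde at low temperature should outrun enolisation and forms the C2–C3 bond of the hexadecane chain, while the new carbinol centre is formed without control, which is irrelevant because step 8 oxidises it.

Step 8
Reactants: 11 1-[(2R,5R)-5-butyloxolan-2-yl]hexadecan-2-ol
Product: 12 1-[(2R,5R)-5-butyloxolan-2-yl]hexadecan-2-one
Conditions: Dess–Martin periodinane (1.3 equiv), NaHCO3, CH2Cl2, 0 → 23 °C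
Reagents that add atoms: none
Why: Dess–Martin oxidation of the secondary alcohol gives the ketone under buffered neutral conditions that should not trigger retro-oxa-Michael opening of the β-alkoxy ketone, so both carbinol epimers converge on 12 with the (2R,5R) ring configuration intact.

**Compound list**

1 | cyclohex-3-en-1-ol (racemic) | OC1CCC=CC1 | starting material
2 | (±)-endo-2-bromo-7-oxabicyclo[2.2.1]heptane, rac-(1R,2R,4S), one enantiomer drawn | Br[C@@H]1C[C@@H]2CC[C@H]1O2 | intermediate
3 | 7-oxabicyclo[2.2.1]hept-2-ene, meso (1R,4S) | C1=C[C@H]2CC[C@@H]1O2 | intermediate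
4 | but-1-ene | C=CCC | starting material
5 | (2S,5R)-2-[(Z)-but-1-en-1-yl]-5-ethenyloxolane | C=C[C@H]1CC[C@@H](/C=C\CC)O1 | intermediate
6 | 9-{2-[(2S,5S)-5-[(Z)-but-1-en-1-yl]oxolan-2-yl]ethyl}-9-borabicyclo[3.3.1]nonane (not isolated) | B1(CC[C@H]2CC[C@@H](/C=C\CC)O2)C2CCCC1CCC2 | intermediate
7 | 2-[(2R,5S)-5-[(Z)-but-1-en-1-yl]oxolan-2-yl]ethan-1-ol | OCC[C@H]1CC[C@@H](/C=C\CC)O1 | intermediate
8 | 2-[(2R,5R)-5-butyloxolan-2-yl]ethan-1-ol | OCC[C@H]1CC[C@@H](CCCC)O1 | intermediate
9 | 2-[(2R,5R)-5-butyloxolan-2-yl]acetaldehyde | O=CC[C@H]1CC[C@@H](CCCC)O1 | intermediate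
10 | tetradecylmagnesium chloride | CCCCCCCCCCCCCC[Mg]Cl | starting material
11 | 1-[(2R,5R)-5-butyloxolan-2-yl]hexadecan-2-ol (carbinol epimers) | CCCCCCCCCCCCCCC(O)C[C@H]1CC[C@@H](CCCC)O1 | intermediate
12 | 1-[(2R,5R)-5-butyloxolan-2-yl]hexadecan-2-one | CCCCCCCCCCCCCCC(=O)C[C@H]1CC[C@@H](CCCC)O1 | target

Total step count: 8
Longest linear sequence: 8 steps (1 → 12); 4 and 10 enter as commercial reagents in steps 3 and 7.

**Steps most likely to fail**

1. Step 3. The risk is incomplete discrimination of the two enantiotopic alkene carbons when a small aliphatic alkylidene (and the methylidene from but-1-ene self-metathesis) carries the chain, together with ring-opening oligomerisation or capping of both termini.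
Fallback, setting out from 3 and returning at 5, uses enzymatic desymmetrisation instead of asymmetric metathesis. Dihydroxylation (OsO4 cat., N-methylmorpholine N-oxide, acetone/H2O) should give meso (1R,2S,3R,4S)-7-oxabicyclo[2.2.1]heptane-2,3-diol F1. Cleavage with NaIO4 gives cis-oxolane-2,5-dicarbaldehyde F2, which is reduced in the same flask with NaBH4 to meso [(2R,5S)-oxolane-2,5-diyl]dimethanol F3. Lipase-catalysed monoacetylation (vinyl acetate; the lipase, for example from Pseudomonas cepacia, is selected by screening so that the hydroxymethyl group on the future vinyl-bearing carbon is acetylated) gives [(2R,5S)-5-(hydroxymethyl)oxolan-2-yl]methyl acetate F4. Dess–Martin oxidation gives [(2R,5S)-5-formyloxolan-2-yl]methyl acetate F5. A Z-selective Wittig reaction with Ph3P=CHCH2CH3 (from [Ph3PCH2CH2CH3]Br and NaN(SiMe3)2, THF, −78 °C) gives [(2R,5S)-5-[(Z)-but-1-en-1-yl]oxolan-2-yl]methyl acetate F6. Methanolysis (K2CO3, MeOH) gives [(2R,5S)-5-[(Z)-but-1-en-1-yl]oxolan-2-yl]methanol F7. Dess–Martin oxidation gives (2R,5S)-5-[(Z)-but-1-en-1-yl]oxolane-2-carbaldehyde F8, and methylenation with Ph3P=CH2 (from [Ph3PCH3]Br and NaN(SiMe3)2) returns to the route at 5.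

2. Step 2. The risk is slow syn-elimination from the endo bromide, with substitution or decomposition at the temperature required and evaporative loss of the volatile alkene.
Fallback, setting out from 1 and returning at 3, replaces base-induced elimination by a selenoxide syn-elimination. Phenylselenoetherification of 1 (PhSeCl, CH2Cl2, −78 °C) should give (±)-endo-2-(phenylselanyl)-7-oxabicyclo[2.2.1]heptane F9. Oxidation with H2O2 gives (±)-endo-2-(phenylseleninyl)-7-oxabicyclo[2.2.1]heptane F10, which is not isolated and on warming eliminates toward C3 (the only syn hydrogen that can give an alkene) to deliver 3.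

3. Step 7. The risk is deprotonation of the β-alkoxy aldehyde by the Grignard reagent, leading to β-elimination with opening of the oxolane and loss of configuration at C2, or reduction of the aldehyde by β-hydride transfer.
Fallback, setting out from 8 and returning at 12, uses acyl substitution instead of addition and re-oxidation. Oxidation of 8 (TEMPO cat., PhI(OAc)2, MeCN/H2O) gives 2-[(2R,5R)-5-butyloxolan-2-yl]acetic acid F11. Amide coupling (MeNHOMe·HCl, EDC·HCl, N-methylmorpholine, CH2Cl2) gives 2-[(2R,5R)-5-butyloxolan-2-yl]-N-methoxy-N-methylacetamide F12. This Weinreb amide reacts with 10 (THF, 0 °C) to give 12 directly after aqueous work-up, so that 9, 11 and step 8 are bypassed.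

**Further compounds**

F1 | step 3 | (1R,2S,3R,4S)-7-oxabicyclo[2.2.1]heptane-2,3-diol (meso, exo,exo) | O[C@H]1[C@@H](O)[C@@H]2CC[C@H]1O2
F2 | step 3 | (2R,5S)-oxolane-2,5-dicarbaldehyde (meso, cis; not isolated) | O=C[C@H]1CC[C@@H](C=O)O1
F3 | step 3 | [(2R,5S)-oxolane-2,5-diyl]dimethanol (meso, cis) | OC[C@H]1CC[C@@H](CO)O1
F4 | step 3 | [(2R,5S)-5-(hydroxymethyl)oxolan-2-yl]methyl acetate | CC(=O)OC[C@H]1CC[C@@H](CO)O1
F5 | step 3 | [(2R,5S)-5-formyloxolan-2-yl]methyl acetate | CC(=O)OC[C@H]1CC[C@@H](C=O)O1
F6 | step 3 | [(2R,5S)-5-[(Z)-but-1-en-1-yl]oxolan-2-yl]methyl acetate | CC(=O)OC[C@H]1CC[C@@H](/C=C\CC)O1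
F7 | step 3 | [(2R,5S)-5-[(Z)-but-1-en-1-yl]oxolan-2-yl]methanol | OC[C@H]1CC[C@@H](/C=C\CC)O1
F8 | step 3 | (2R,5S)-5-[(Z)-but-1-en-1-yl]oxolane-2-carbaldehyde | O=C[C@H]1CC[C@@H](/C=C\CC)O1
F9 | step 2 | (±)-endo-2-(phenylselanyl)-7-oxabicyclo[2.2.1]heptane, rac-(1R,2R,4S), one enantiomer drawn | c1ccccc1[Se][C@@H]1C[C@@H]2CC[C@H]1O2
F10 | step 2 | (±)-endo-2-(phenylseleninyl)-7-oxabicyclo[2.2.1]heptane (selenoxide, mixture at selenium; not isolated) | O=[Se](c1ccccc1)[C@@H]1C[C@@H]2CC[C@H]1O2
F11 | step 7 | 2-[(2R,5R)-5-butyloxolan-2-yl]acetic acid | OC(=O)C[C@H]1CC[C@@H](CCCC)O1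
F12 | step 7 | 2-[(2R,5R)-5-butyloxolan-2-yl]-N-methoxy-N-methylacetamide | CON(C)C(=O)C[C@H]1CC[C@@H](CCCC)O1
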